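**Retrosynthetic overview**
1. Ester C–O: target 14 ⇒ phenol-alcohol 12 + angelic anhydride 13 (alkoxide acylation, last step).
2. C=CH2: 12 ⇒ α-hydroxy aryl ketone 11 (Wittig methylenation).
3. Key Ar–C(=O) bond: 11 ⇒ aryl ester 9, by a light-driven 1,3-acyl shift (photo-Fries) to the only free ortho carbon.
4. 9 ⇒ phenol 7 (Dakin oxidation of aldehyde 5) + acid 4 ⇒ methyl (S)-glycidate 1 + isobutenyl Grignard 2; the stereocentre is the glycidate carbon.
5. No ring is built: the benzene ring is bought in 5, and the epoxide of 1 is opened in step 1.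

Assumption: 1, 2 (0.5 M in THF), 5 and 13 are catalogue compounds; 1 is the only source of chirality.

**Step 1**
Reactants: 1 methyl (2S)-oxirane-2-carboxylate; 2 (2-methylprop-1-en-1-yl)magnesium bromide
Product: 4 (2S)-2-hydroxy-5-methylhex-4-enoic acid, via methyl ester 3 (not isolated)
Conditions: CuI (10 mol %), THF, −40 → −20 °C; then LiOH, H2O, 0 → 20 °C; 1 M HCl to pH 3
Reagents that add atoms: lithium hydroxide, [Li+].[OH-]
Why: Copper-catalysed Grignard opening of a glycidic ester is an SN2 attack at the unsubstituted C3, so the purchased C2–O stereocentre is untouched, and saponification of the α-hydroxy ester at 0–20 °C in the same pot does not epimerise it.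

**Step 2**
Reactants: 5 2,4-dimethoxy-3-methylbenzaldehyde
Product: 7 2,4-dimethoxy-3-methylphenol, via aryl formate 6 (not isolated)
Conditions: 3-chloroperbenzoic acid (mCPBA), CH2Cl2, 0 → 20 °C; then MeOH, K2CO3 (10 mol %), 20 °C
Reagents that add atoms: 3-chloroperbenzoic acid, O=C(OO)c1cccc(Cl)c1
Why: Dakin-type Baeyer–Villiger oxidation, in which the electron-rich aryl group migrates to give the formate, which is methanolysed at once.

**Step 3**
Reactants: 4 (2S)-2-hydroxy-5-methylhex-4-enoic acid; 7 2,4-dimethoxy-3-methylphenol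
Product: 9 2,4-dimethoxy-3-methylphenyl (2S)-2-hydroxy-5-methylhex-4-enoate, via O-acylisourea 8 (not isolated)
Conditions: N,N'-diisopropylcarbodiimide (slow addition), 4-(dimethylamino)pyridine (10 mol %), 7 (2 equiv), CH2Cl2, 0 → 20 °C
Reagents that add atoms: none
Why: Steglich esterification, in which the phenol (in excess) takes the activated acyl group faster than the hindered, electron-poor α-hydroxyl of a second acid molecule, and the stereocentre is not enolised at 0 °C.

**Step 4**
Reactants: 9 2,4-dimethoxy-3-methylphenyl (2S)-2-hydroxy-5-methylhex-4-enoate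
Product: 11 (2S)-2-hydroxy-1-(2-hydroxy-3,5-dimethoxy-4-methylphenyl)-5-methylhex-4-en-1-one, via ortho-acyl dienone 10 (not isolated)
Conditions: hν (254 nm, low-pressure Hg lamp, quartz flow cell), degassed MeCN (0.01 M), 20 °C
Reagents that add atoms: none
Why: Proposed new method: a photo-Fries 1,3-acyl shift of an aryl ester of an unprotected, enantiopure α-hydroxy acid, a substrate class that I believe has not been reported for this reaction; singlet excitation of the aryl ester homolyses the ArO–C(=O) bond to a caged phenoxyl/α-hydroxyacyl radical pair, which recombines at C6 (the only ortho or para carbon bearing hydrogen, C2 and C4 carrying OMe and giving only reversible ipso adducts), and dienone 10 tautomerises to the hydrogen-bonded o-hydroxyaryl ketone, which is photostable through excited-state proton transfer; cage recombination (sub-nanosecond) should outrun decarbonylation of the α-hydroxyacyl radical (estimated 10^5–10^6 s−1), and the stereocentre is never a radical or enolisable centre, so configuration is retained; the closest known reaction type is the photo-Fries rearrangement of simple aryl alkanoates and benzoates.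

**Step 5**
Reactants: 11 (2S)-2-hydroxy-1-(2-hydroxy-3,5-dimethoxy-4-methylphenyl)-5-methylhex-4-en-1-one
Product: 12 6-[(3S)-3-hydroxy-6-methylhepta-1,5-dien-2-yl]-2,4-dimethoxy-3-methylphenol
Conditions: Ph3PCH3Br (4 equiv), KOtBu (3.8 equiv), THF, 0 °C; add 11; 0 → 40 °C
Reagents that add atoms: methyltriphenylphosphonium bromide, C[P+](c1ccccc1)(c1ccccc1)c1ccccc1.[Br-]
Why: Wittig methylenation with excess ylide, as used for 2-hydroxyacetophenones and α-ketols: two equivalents only deprotonate the phenol and the alcohol, and the resulting α-oxido group blocks enolisation toward the stereocentre, so it is not epimerised.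

**Step 6**
Reactants: 12 6-[(3S)-3-hydroxy-6-methylhepta-1,5-dien-2-yl]-2,4-dimethoxy-3-methylphenol; 13 (2Z)-2-methylbut-2-enoic anhydride (angelic anhydride)
Product: 14 (3S)-2-(2-hydroxy-3,5-dimethoxy-4-methylphenyl)-6-methylhepta-1,5-dien-3-yl (2Z)-2-methylbut-2-enoate
Conditions: LiN(SiMe3)2 (2.1 equiv), THF, −78 °C; 13 (1.05 equiv), −78 → −30 °C; AcOH quench
Reagents that add atoms: none
Why: Acylation of a lithium alkoxide by the anhydride without a nucleophilic catalyst keeps the Z double bond; in the dianion the alkoxide is the stronger nucleophile, and any aryl angelate formed relays its acyl group to the alkoxide because alkyl ester plus phenoxide is the thermodynamic sink.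

**Compound list**
1 | methyl (2S)-oxirane-2-carboxylate (methyl (S)-glycidate) | COC(=O)[C@@H]1CO1 | starting material
2 | (2-methylprop-1-en-1-yl)magnesium bromide | CC(C)=C[Mg]Br | starting material
3 | methyl (2S)-2-hydroxy-5-methylhex-4-enoate (not isolated) | COC(=O)[C@@H](O)CC=C(C)C | intermediate
4 | (2S)-2-hydroxy-5-methylhex-4-enoic acid | OC(=O)[C@@H](O)CC=C(C)C | intermediate
5 | 2,4-dimethoxy-3-methylbenzaldehyde | COc1ccc(C=O)c(OC)c1C | starting material
6 | 2,4-dimethoxy-3-methylphenyl formate (not isolated) | COc1ccc(OC=O)c(OC)c1C | intermediate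
7 | 2,4-dimethoxy-3-methylphenol | COc1ccc(O)c(OC)c1C | intermediate
8 | O-acylisourea of 4 and N,N'-diisopropylcarbodiimide (not isolated) | CC(C)NC(=NC(C)C)OC(=O)[C@@H](O)CC=C(C)C | intermediate
9 | 2,4-dimethoxy-3-methylphenyl (2S)-2-hydroxy-5-methylhex-4-enoate | COc1ccc(OC(=O)[C@@H](O)CC=C(C)C)c(OC)c1C | intermediate
10 | 6-[(2S)-2-hydroxy-5-methylhex-4-enoyl]-2,4-dimethoxy-3-methylcyclohexa-2,4-dien-1-one, both epimers at C6 (not isolated) | O=C1C(C(=O)[C@@H](O)CC=C(C)C)C=C(OC)C(C)=C1OC | intermediate
11 | (2S)-2-hydroxy-1-(2-hydroxy-3,5-dimethoxy-4-methylphenyl)-5-methylhex-4-en-1-one | COc1cc(C(=O)[C@@H](O)CC=C(C)C)c(O)c(OC)c1C | intermediate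
12 | 6-[(3S)-3-hydroxy-6-methylhepta-1,5-dien-2-yl]-2,4-dimethoxy-3-methylphenol | C=C(c1cc(OC)c(C)c(OC)c1O)[C@H](CC=C(C)C)O | intermediate
13 | (2Z)-2-methylbut-2-enoic anhydride (angelic anhydride) | C/C=C(/C)C(=O)OC(=O)/C(C)=C\C | starting material
14 | (3S)-2-(2-hydroxy-3,5-dimethoxy-4-methylphenyl)-6-methylhepta-1,5-dien-3-yl (2Z)-2-methylbut-2-enoate | C=C(c1cc(OC)c(C)c(OC)c1O)[C@H](CC=C(C)C)OC(=O)/C(C)=C\C | target

**Step count**
Total: 6 steps. Longest linear sequence: 5 steps (1, 3, 4, 5, 6); step 2 is a side branch.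

**Three steps most likely to fail**

Step 3 (self-esterification of the unprotected hydroxy acid). The fallback sets out from 4 and comes back at 9. Acid 4 is silylated twice (TBSCl, imidazole, DMF) to tert-butyldimethylsilyl (2S)-2-[(tert-butyldimethylsilyl)oxy]-5-methylhex-4-enoate F1. K2CO3 in MeOH–H2O cleaves only the silyl ester to give (2S)-2-[(tert-butyldimethylsilyl)oxy]-5-methylhex-4-enoic acid F2. F2 is coupled with 7 (N,N'-diisopropylcarbodiimide, 4-(dimethylamino)pyridine) to 2,4-dimethoxy-3-methylphenyl (2S)-2-[(tert-butyldimethylsilyl)oxy]-5-methylhex-4-enoate F3. HF·pyridine in THF at 0 °C, which spares the aryl ester, then removes the silyl ether and gives 9.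

Step 4 (the new step; radical escape, decarbonylation or low conversion). The fallback uses known chemistry, sets out from 3 (isolated from step 1 by an aqueous NH4Cl quench before LiOH is added) and from 7, and comes back at 11. Ester 3 is converted with MeNHOMe·HCl and i-PrMgCl (THF, −20 °C) into the Weinreb amide (2S)-2-hydroxy-N-methoxy-N,5-dimethylhex-4-enamide F4. Phenol 7 is protected (MOMCl, i-Pr2NEt) as 1,3-dimethoxy-4-(methoxymethoxy)-2-methylbenzene F5. F5 is lithiated ortho to the OMOM group (n-BuLi, TMEDA, THF, 0 °C) to [3,5-dimethoxy-2-(methoxymethoxy)-4-methylphenyl]lithium F6. F6 is added at −78 °C to F4 (pre-deprotonated with one equivalent of i-PrMgCl) to give (2S)-1-[3,5-dimethoxy-2-(methoxymethoxy)-4-methylphenyl]-2-hydroxy-5-methylhex-4-en-1-one F7. HCl in MeOH at 0 °C removes the MOM group and gives 11.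

Step 5 (sluggish methylenation of the doubly deprotonated ketone). The fallback sets out from 11 and comes back at 14, reversing the order of the last two operations. The secondary hydroxyl of 11 is acylated with 13 (pyridine, CH2Cl2, 0 → 20 °C, no 4-(dimethylamino)pyridine), the phenol being held in a hydrogen bond to the ketone, to give (2S)-1-(2-hydroxy-3,5-dimethoxy-4-methylphenyl)-5-methyl-1-oxohex-4-en-2-yl (2Z)-2-methylbut-2-enoate F8. The ketone of F8 is then methylenated with the non-basic Lombardo reagent (Zn, CH2Br2, TiCl4, THF–CH2Cl2, 0 → 20 °C, excess), which leaves esters and the α-stereocentre alone, to give 14.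

**Further compounds**
F1 | step 3 | tert-butyldimethylsilyl (2S)-2-[(tert-butyldimethylsilyl)oxy]-5-methylhex-4-enoate | CC(C)(C)[Si](C)(C)OC(=O)[C@@H](O[Si](C)(C)C(C)(C)C)CC=C(C)C
F2 | step 3 | (2S)-2-[(tert-butyldimethylsilyl)oxy]-5-methylhex-4-enoic acid | OC(=O)[C@@H](O[Si](C)(C)C(C)(C)C)CC=C(C)C
F3 | step 3 | 2,4-dimethoxy-3-methylphenyl (2S)-2-[(tert-butyldimethylsilyl)oxy]-5-methylhex-4-enoate | COc1ccc(OC(=O)[C@@H](O[Si](C)(C)C(C)(C)C)CC=C(C)C)c(OC)c1C
F4 | step 4 | (2S)-2-hydroxy-N-methoxy-N,5-dimethylhex-4-enamide | CON(C)C(=O)[C@@H](O)CC=C(C)C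
F5 | step 4 | 1,3-dimethoxy-4-(methoxymethoxy)-2-methylbenzene | COCOc1ccc(OC)c(C)c1OC
F6 | step 4 | [3,5-dimethoxy-2-(methoxymethoxy)-4-methylphenyl]lithium | [Li]c1cc(OC)c(C)c(OC)c1OCOC
F7 | step 4 | (2S)-1-[3,5-dimethoxy-2-(methoxymethoxy)-4-methylphenyl]-2-hydroxy-5-methylhex-4-en-1-one | COCOc1c(OC)c(C)c(OC)cc1C(=O)[C@@H](O)CC=C(C)C
F8 | step 5 | (2S)-1-(2-hydroxy-3,5-dimethoxy-4-methylphenyl)-5-methyl-1-oxohex-4-en-2-yl (2Z)-2-methylbut-2-enoate | COc1cc(C(=O)[C@H](CC=C(C)C)OC(=O)/C(C)=C\C)c(O)c(OC)c1C
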